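You need two amounts for this flask: R, the free monomer reacted, which over the charge gives c, and the number of chains begun, which divides the monomer in chains to give dp. For the chains I take the chain budget B, the initiator charged, 10.0 mM, counting one chain per initiator, so that R/B is my reckoning of dp.

the same everywhere: initiator 10 mM
- south: free monomer 0.10 M; run made earlier
- north-east: free monomer 0.40 M; run made earlier
- flask: free monomer 0.20 M; time 12 h

- south (time / h: monomer in chains / %, free monomer / %): 1.00: 0.1, 100.5; 1.50: 0, 99.9; 2.50: 0.2, 100.5; 4.00: 0.3, 100.4; 8.00: 0.6, 99.5; 12.0: 0.1, 99.8
- north-east (time / h: monomer in chains / %, free monomer / %): 1.00: 50.9, 46.8; 1.50: 52.3, 46.0; 2.50: 53.3, 45.5; 4.00: 52.9, 45.1; 8.00: 53.1, 44.8; 12.0: 51.8, 45.5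

(standard deviation of a reading: 0.5 percentage points)

* average number of monomer units in a chain (chains begun, living or dead) at 12 h
* part of the free monomer that has reacted at 12 h

- the average divides the monomer in chains by the number of chains begun, living and dead together
- the numbers in the tables scatter by 0.5 percentage points (one standard deviation)
- the earlier runs do not show the number of chains; that part of a forecast is a guess

Which number has to be known well? Time need not be, for the north-east run reads 45.5% free monomer after 2.50 h and 45.5% after 12.0 h. In this reckoning an error in B passes into dp in proportion and leaves c untouched. The one to know well is Mc, the concentration of free monomer at which I take the flask to stand still, as the north-east run does (a ceiling concentration, if that is what it is), since I reckon R as the charge less Mc, a difference smaller than the charge. The scatter of a single north-east reading is worth 0.00200 M in Mc. Taking the mean of the north-east readings from 2.50 h on, I reckon: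

Mc = 0.181 M

R = 0.0191 M, so c = 9.55%

dp ≈ R/B = 1.91

The forecast, higher than mine on c, says 20 and 12.5%: “The chain count is a guess, so dp is uncertain.”

The flask gives dp = 6.47 and c = 32.3%.

    free monomer + initiator → living end + monomer in chains (k = 0.0180 M⁻¹ s⁻¹)
    free monomer + living end → monomer in chains + living end, rate k2*[living end]*[free monomer] (k = 0.0890 M⁻¹ s⁻¹)
    monomer in chains + living end → free monomer + living end, rate k3*[living end] as long as [monomer in chains] is above zero (k = 0.0120 s⁻¹)
    living end + monomer in chains → dead end A (k = 0.00340 M⁻¹ s⁻¹)
    initiator → spent initiator B (k = 5.30 × 10⁻⁴ s⁻¹)

The flask's free monomer stands at 0.135 M after 12.0 h, below my Mc. With the reacted amount of the flask, R/B becomes 6.47, beside its dp of 6.47; these are two different ratios, for the reacted amount holds dead end A as well, 4.33% of the charge, and 0.00134 M of B went to spent initiator B. The neighbour charged with 0.80 M of free monomer, with the same initiator, reaches c = 53.4%, so its R/B is 42.7, and its dp is 43.3.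

Readings and results come from a simulation with constants of no real substance, and the scatter is random.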